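(The numbers in the tables were computed with constants of no real substance, and the scatter is random.)

Saturday's flask, charged with half the G of Wednesday's, loses J faster in percent of its own charge than Wednesday's does: 11 percentage points in 12.0 h against 5 points in 7.00 h.

| setting | Wednesday's | Saturday's | flask |
|---|---|---|---|
| G | 1.5 M | 0.75 M | 1.5 M |
| D | 75 mM | 75 mM | 75 mM |
| remark | the very flask that is asked about, followed so far | run made earlier |  |
| time |  |  | 50 h |

- Wednesday's (time / h: J / %): 1.00: 19.9; 2.00: 24.1; 4.00: 24.7; 8.00: 25.0; 15.0: 20.0
- Saturday's (time / h: J / %): 1.00: 22.8; 3.00: 28.7; 8.00: 26.2; 20.0: 15.3; 48.0: 0.6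

(standard deviation of a reading: 0.5 percentage points)

- the best time, 50 h at the latest, for J
- the amount of J, in percent of the G charged, at that time
- earliest time at which at least nineteen twentieths of that best amount are there
- latest time at which they still are

- in percentages every species weighs as the G in it: one E counts as two
- what may be going on: J <-> X; J + Q -> G + Q; 2 G -> E; G + Q -> J + Q; G + D -> Q + J

Saturday's readings at 8.00 h and 20.0 h give 6.81 mM/h as r, the concentration of J lost per hour past the top, taken as constant (zero order in J). That line meets zero at 36.8 h, before Saturday's 0.6% at 48.0 h, so this last reading is left out of r. Wednesday's last pair gives 10.7 mM/h, but its span is shorter than Saturday's and a point there weighs twice as much in concentration, so Saturday's value is carried, on the assumption that equal D gives equal r.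

The opposite outcome would be Wednesday's flask holding 95.0% of its 25.0% reading up to 50 h, which allows a loss of 0.446 mM/h. But r stands 15.3 times above that, so the top lies early. In this flask r is a fraction 0.00454 /h of the G charged. A line of that slope through the midpoint of the 8.00 h and 15.0 h readings crosses 95.0% of the 8.00 h reading at 8.75 h.

The forecast gives 25.2% at 6 h, held from 1.9 h to 10.5 h, later than this line, from “A smooth curve through 4, 8 and 15 h”.

The flask gives 25.4% at 4.37 h, held from 2.24 h to 8.49 h.

    J ⇌ X (K = 0.420, k = 1.60 × 10⁻⁴ /s)
    J + Q → G + Q, rate k2*[Q] as long as [J] is above zero (k = 2.30 × 10⁻⁴ /s)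
    2 G → E (k = 1.20 × 10⁻⁴ /M/s)
    G + Q → J + Q, rate k4*[Q]*[G] (k = 0.00180 /M/s)
    G + D → Q + J (k = 0.00300 /M/s)

Q stands at 0.0750 M at 4.37 h and at 0.0750 M at 50.0 h. Carried on from 8.49 h, r puts J at 5.28% at 50.0 h, and the flask holds 4.86%. The same flask read at 12.0 h comes out at 22.5% by r, and it holds 22.6%.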